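**Strategy.** The synthesis rests on cutting the C7–C8 bond of the seven-membered ring (C1, C5–C10). The oxygens on C6 and C9 stand in a 1,4-relationship, so C7 and C8 are both α-carbons of ketones and are joined as two enolates under oxidation. In one operation, divalent copper couples the bis-lithium enolate of a diketone, which closes the cycloheptane as its 6,9-dione and places the C8 methyl group. The precursor is a cyclopentane that already holds the stereocentres C1, C4 and C5: acetyl on C5, methyl and 2-oxobutyl on C1 (the latter trans to the acetyl), and the C4 isopropyl carbinol as its triethylsilyl ether.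

Key step: step 10

Assumption: atoms are numbered as in the target (C1 ring-fusion C–CH3, C2/C3 ring CH2, C4 C(OH)iPr, C5 ring-fusion CH, C6 CH–O-aroyl, C7 CH2, C8 C(OH)CH3, C9 CHOH, C10 CH2) and bicyclic names use these locants; β is the face of the C1 methyl; the C8 centre of the ring-closed ketones is expected as an epimer mixture and is drawn as the 8α-methyl epimer.

**Step 1**
Reactants: 1 2-ethylacrolein
Product: 2 2-methylidenebutan-1-ol
Conditions: NaBH4, CeCl3·7H2O, MeOH, 0 °C
Reagents that add atoms: none
Why: Luche reduction delivers hydride 1,2 to the enal, so the 1,1-disubstituted alkene is kept.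

**Step 2**
Reactants: 2 2-methylidenebutan-1-ol
Product: 3 2-(chloromethyl)but-1-ene
Conditions: MsCl, 2,4,6-collidine, LiCl, DMF, 0 °C
Reagents that add atoms: lithium chloride [Li+].[Cl-]
Why: The mesylate formed in situ is displaced by chloride (Collington–Meyers chlorination), and direct and allylic displacement give the same product because the two allyl termini are equivalent.

**Step 3**
Reactants: 3 2-(chloromethyl)but-1-ene; 4 3-ethoxycyclopent-2-en-1-one
Product: 7 3-(2-methylidenebutyl)cyclopent-2-en-1-one, via Grignard reagent 5 (not isolated), via magnesium alkoxide adduct 6 (not isolated)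
Conditions: Mg, THF, 0 °C; add 4, 0 °C → rt; 1 M HCl, 0 °C
Reagents that add atoms: none
Why: Stork–Danheiser sequence, in which the allylic Grignard reagent adds 1,2 to the vinylogous ester and cold dilute acid hydrolyses the enol ether with loss of water to transpose the enone without moving the side-chain alkene into conjugation.

**Step 4**
Reactants: 7 3-(2-methylidenebutyl)cyclopent-2-en-1-one
Product: 9 (R)-trimethylsilyl enol ether with the C1 quaternary centre, via aluminium enolate 8 (not isolated)
Conditions: Me3Al, Cu(O2CC4H3S) (copper thiophene-2-carboxylate, monovalent copper, 5 mol %), chiral phosphoramidite ligand (10 mol %), Et2O, −30 °C; then TMSOTf, THF, −30 → 0 °C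
Reagents that add atoms: trimethylaluminium C[Al](C)C; trimethylsilyl trifluoromethanesulfonate C[Si](C)(C)OS(=O)(=O)C(F)(F)F
Why: Copper-catalysed asymmetric conjugate addition of Me3Al to a β-substituted cyclic enone builds the quaternary C1 centre, the ligand antipode being chosen so that methyl is delivered to the face that gives (R), and the aluminium enolate is trapped as the regiodefined silyl enol ether.

**Step 5**
Reactants: 9 (R)-trimethylsilyl enol ether; 10 acetaldehyde
Product: 12 (2S,3R)-2-(1-hydroxyethyl)-3-methyl-3-(2-methylidenebutyl)cyclopentan-1-one, via lithium enolate 11 (not isolated)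
Conditions: MeLi, THF, 0 °C; then 10, −78 °C; AcOH, −78 °C
Reagents that add atoms: none
Why: MeLi cleaves the Si–O bond to give the lithium enolate only at C5, and in the aldol addition acetaldehyde should approach anti to the larger 2-methylidenebutyl group, placing the side chain cis to the C1 methyl (5S), while the carbinol centre is uncontrolled and is oxidised in step 7.

**Step 6**
Reactants: 12 aldol adduct
Product: 13 (1R,2S,3R)-2-(1-hydroxyethyl)-3-methyl-3-(2-methylidenebutyl)-1-(propan-2-yl)cyclopentan-1-ol
Conditions: iPrMgCl (3.5 equiv), CeCl3, THF, −78 → 0 °C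
Reagents that add atoms: isopropylmagnesium chloride CC(C)[Mg]Cl
Why: The weakly basic organocerium reagent (Imamoto conditions) adds to the enolisable ketone after the first equivalent has deprotonated the side-chain hydroxyl, and attack anti to the adjacent C5 side chain sets the C4 hydroxyl cis to that chain (4R).

**Step 7**
Reactants: 13 diol
Product: 14 1-[(1R,2R,5R)-2-hydroxy-5-methyl-5-(2-methylidenebutyl)-2-(propan-2-yl)cyclopentyl]ethan-1-one
Conditions: Dess–Martin periodinane, NaHCO3, CH2Cl2, 0 °C → rt
Reagents that add atoms: none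
Why: Dess–Martin oxidation converts the only oxidisable (secondary) hydroxyl into the C6 ketone, and the buffer keeps the tertiary β-hydroxy ketone from losing water.

**Step 8**
Reactants: 14 β-hydroxy ketone
Product: 15 C4 triethylsilyl ether of 14
Conditions: TESOTf, 2,6-lutidine, CH2Cl2, −78 → 0 °C
Reagents that add atoms: triethylsilyl trifluoromethanesulfonate CC[Si](CC)(CC)OS(=O)(=O)C(F)(F)F
Why: A silyl triflate with a hindered pyridine base silylates the tertiary hydroxyl at low temperature without enolising the methyl ketone, and the ether later blocks retro-aldol cleavage under the basic conditions of step 10.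

**Step 9**
Reactants: 15 silyl ether alkene
Product: 17 1-[(1R,2R,3R)-2-acetyl-1-methyl-3-(propan-2-yl)-3-(triethylsilyloxy)cyclopentyl]butan-2-one, via ozonide 16 (not isolated)
Conditions: O3, CH2Cl2, −78 °C; then PPh3, −78 °C → rt
Reagents that add atoms: ozone [O-][O+]=O
Why: Ozonolysis with reductive work-up cleaves the single 1,1-disubstituted alkene to the C9 ethyl ketone and leaves the silyl ether and the C6 ketone untouched.

**Step 10**
Reactants: 17 diketone precursor
Product: 19 trans-fused 1,8-dimethyl-4-(propan-2-yl)-4-(triethylsilyloxy)bicyclo[5.3.0]decane-6,9-dione, via bis-lithium enolate 18 (not isolated)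
Conditions: LiN(iPr)2 (2.2 equiv), THF, −78 °C, slow addition of 17; then Cu(OTf)2 (2.2 equiv) in iPrCN, −78 → −20 °C; 0.005 M
Reagents that add atoms: none
Why: Proposed new method: LiN(iPr)2 removes the unhindered C7 methyl and C8 methylene protons to give bis-enolate 18, one-electron oxidation of one enolate by divalent copper gives an α-keto radical that adds to the enolate carbon of the other arm, and a second oxidation of the resulting ketyl delivers the 1,4-diketone. The closest known reaction type is the intramolecular oxidative coupling of ketone bis-enolates with CuCl2, Cu(OTf)2 or Fe(acac)3, which is established for smaller rings but not for a seven-membered one. The seven-membered ring (C1, C5 to C10) closes by 7-endo-trig attack of the radical on the enolate double bond of the other arm, and the trans-1,2 arrangement of the two arms on the cyclopentane leads to the unstrained trans-fused bicycle. The new C8 centre is not controlled by any element, since it is epimerisable next to the C9 carbonyl, and it is erased when C8 becomes sp2 in step 13. The step needs kinetic enolisation at C7 and C8 only, which the substrate secures because C5 is a methine between two quaternary carbons and C10 is neopentyl, and it needs ring closure to beat intermolecular coupling, which high dilution secures. Because the two carbonyls are 1,5-related, 17 is added slowly to excess base at −78 °C so that the mono-enolate is deprotonated again before it can close to a six-membered aldol, and leaving C5 untouched keeps the β-silyloxy group from eliminating.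

**Step 11**
Reactants: 19 silyloxy dione
Product: 20 4β-hydroxy-1,8-dimethyl-4-(propan-2-yl)bicyclo[5.3.0]decane-6,9-dione
Conditions: HF·pyridine, pyridine/THF, 0 °C → rt
Reagents that add atoms: none
Why: Buffered fluoride cleaves the Si–O bond under non-basic conditions, so the liberated β-hydroxy ketone cannot undergo retro-aldol opening.

**Step 12**
Reactants: 20 hydroxy dione
Product: 22 4β,6α-dihydroxy-1,8-dimethyl-4-(propan-2-yl)bicyclo[5.3.0]decan-9-one, via C4-O-bound acetoxyborohydride 21 (not isolated)
Conditions: Me4NBH(OAc)3, MeCN/AcOH (1:1), −30 → 0 °C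
Reagents that add atoms: none
Why: In this Evans–Saksena directed reduction the borohydride bound to the C4 oxygen delivers hydride through a six-membered transition state to the β face of C6, giving the anti-1,3-diol (6α-OH, 6S), while the C9 ketone has no neighbouring hydroxyl and should not be reduced by this mild reagent.

**Step 13**
Reactants: 22 diol ketone
Product: 23 4,6,9-tris(trimethylsilyloxy)-8-ene (bis-silyl ether and C8=C9 silyl enol ether)
Conditions: TMSCl, NaI, Et3N, MeCN, rt → 40 °C
Reagents that add atoms: chlorotrimethylsilane C[Si](C)(C)Cl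
Why: Iodotrimethylsilane formed in situ with Et3N silylates both hydroxyls and gives the thermodynamic, more substituted silyl enol ether towards C8 (the C10 side is neopentyl and less substituted), which removes the C8 stereocentre.

**Step 14**
Reactants: 23 tris-silyl compound
Product: 25 C9 enol triflate of the 4,6-bis(trimethylsilyl) ether, via lithium enolate 24 (not isolated)
Conditions: MeLi, THF, 0 °C; then PhNTf2, −78 → 0 °C; aq. NH4Cl
Reagents that add atoms: N-phenylbis(trifluoromethanesulfonimide) O=S(=O)(N(c1ccccc1)S(=O)(=O)C(F)(F)F)C(F)(F)F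
Why: MeLi cleaves the enol Si–O bond much faster than the alkyl silyl ethers and gives the lithium enolate with fixed C8=C9 regiochemistry, which is O-sulfonylated by the triflimide.

**Step 15**
Reactants: 25 enol triflate
Product: 27 1,8-dimethyl-4-(propan-2-yl)bicyclo[5.3.0]dec-8-ene-4β,6α-diol, via bis-silyl alkene 26 (not isolated)
Conditions: Pd(OAc)2 (5 mol %), PPh3, Bu3N, HCO2H, DMF, 60 °C; then K2CO3 (cat.), MeOH, rt
Reagents that add atoms: none
Why: Oxidative addition of the enol triflate to zerovalent palladium, formate-to-hydride exchange and reductive elimination give the C8=C9 alkene, and methanolysis then removes both trimethylsilyl ethers.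

**Step 16**
Reactants: 27 diol alkene
Product: 28 8α,9α-epoxy-1,8-dimethyl-4-(propan-2-yl)bicyclo[5.3.0]decane-4β,6α-diol
Conditions: VO(acac)2 (5 mol %), tBuOOH (decane), CH2Cl2, 0 °C
Reagents that add atoms: tert-butyl hydroperoxide CC(C)(C)OO
Why: In this hydroxyl-directed epoxidation the vanadate ester of the homoallylic 6α-hydroxyl delivers oxygen to the α face of C8=C9, which is also the open face because the C1 methyl shields the β face, giving the 8α,9α-epoxide (8R,9S).

**Step 17**
Reactants: 28 epoxy diol; 29 4-(benzyloxy)benzoyl chloride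
Product: 30 C6 4-(benzyloxy)benzoate of 28
Conditions: Et3N, DMAP, CH2Cl2, 0 °C → rt
Reagents that add atoms: none
Why: DMAP-catalysed acylation takes the secondary C6 hydroxyl only, since the tertiary C4 hydroxyl is inert and the epoxide tolerates the buffered conditions.

**Step 18**
Reactants: 30 epoxy ester
Product: 31 4β,8β,9α-trihydroxy-1,8-dimethyl-4-(propan-2-yl)bicyclo[5.3.0]decan-6α-yl 4-(benzyloxy)benzoate
Conditions: HClO4 (cat.), THF/H2O, 0 °C → rt
Reagents that add atoms: water O
Why: In the acid-catalysed epoxide hydrolysis water attacks the tertiary C8 of the protonated epoxide from the β face with inversion while the C9–O bond is retained, giving the trans-diol with 8β-OH (8S) and 9α-OH (9S).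

**Step 19**
Reactants: 31 benzyl-protected ester
Product: 32 CNP0197754.1
Conditions: H2 (1 atm), Pd/C (palladium on carbon, 10 %), EtOAc, rt
Reagents that add atoms: none
Why: Hydrogenolysis cleaves the benzyl aryl ether and nothing else, because no alkene or other reducible group remains and the alkyl aryl ester is stable.

**Compound list**
1 | 2-ethylacrolein (2-methylidenebutanal) | C=C(CC)C=O | starting material
2 | 2-methylidenebutan-1-ol | C=C(CC)CO | intermediate
3 | 2-(chloromethyl)but-1-ene | C=C(CC)CCl | intermediate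
4 | 3-ethoxycyclopent-2-en-1-one | CCOC1=CC(=O)CC1 | starting material
5 | (2-methylidenebutyl)magnesium chloride (not isolated) | C=C(CC)C[Mg]Cl | intermediate
6 | chloromagnesium 3-ethoxy-1-(2-methylidenebutyl)cyclopent-2-en-1-olate, racemic (not isolated) | CCOC1=CC(O[Mg]Cl)(CC(=C)CC)CC1 | intermediate
7 | 3-(2-methylidenebutyl)cyclopent-2-en-1-one | O=C1C=C(CC(=C)CC)CC1 | intermediate
8 | dimethylaluminium (5R)-5-methyl-5-(2-methylidenebutyl)cyclopent-1-en-1-olate (not isolated) | C[Al](C)OC1=C[C@@](C)(CC(=C)CC)CC1 | intermediate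
9 | trimethyl{[(5R)-5-methyl-5-(2-methylidenebutyl)cyclopent-1-en-1-yl]oxy}silane | C[Si](C)(C)OC1=C[C@@](C)(CC(=C)CC)CC1 | intermediate
10 | acetaldehyde | CC=O | starting material
11 | lithium (5R)-5-methyl-5-(2-methylidenebutyl)cyclopent-1-en-1-olate (not isolated) | [Li]OC1=C[C@@](C)(CC(=C)CC)CC1 | intermediate
12 | (2S,3R)-2-(1-hydroxyethyl)-3-methyl-3-(2-methylidenebutyl)cyclopentan-1-one (side chain cis to the ring methyl; both carbinol epimers) | CC(O)[C@H]1C(=O)CC[C@]1(C)CC(=C)CC | intermediate
13 | (1R,2S,3R)-2-(1-hydroxyethyl)-3-methyl-3-(2-methylidenebutyl)-1-(propan-2-yl)cyclopentan-1-ol (ring OH cis to the hydroxyethyl group; carbinol epimers) | CC(O)[C@H]1[C@](O)(C(C)C)CC[C@]1(C)CC(=C)CC | intermediate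
14 | 1-[(1R,2R,5R)-2-hydroxy-5-methyl-5-(2-methylidenebutyl)-2-(propan-2-yl)cyclopentyl]ethan-1-one | CC(=O)[C@H]1[C@](O)(C(C)C)CC[C@]1(C)CC(=C)CC | intermediate
15 | 1-[(1R,2R,5R)-2-methyl-2-(2-methylidenebutyl)-5-(propan-2-yl)-5-(triethylsilyloxy)cyclopentyl]ethan-1-one | CC(=O)[C@H]1[C@](O[Si](CC)(CC)CC)(C(C)C)CC[C@]1(C)CC(=C)CC | intermediate
16 | 1,2,4-trioxolane (secondary ozonide) formed at the methylidene group of 15 (not isolated) | CC(=O)[C@H]1[C@](O[Si](CC)(CC)CC)(C(C)C)CC[C@]1(C)CC2(CC)OCOO2 | intermediate
17 | 1-[(1R,2R,3R)-2-acetyl-1-methyl-3-(propan-2-yl)-3-(triethylsilyloxy)cyclopentyl]butan-2-one (key-step precursor; acetyl trans to the 2-oxobutyl arm, cis to the silyloxy group) | CC(C)[C@]1(O[Si](CC)(CC)CC)CC[C@](C)(CC(=O)CC)[C@H]1C(C)=O | intermediate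
18 | dilithium bis-enolate of 17, C6(OLi)=C7 and C9(OLi)=C8 (not isolated) | CC(C)[C@]1(O[Si](CC)(CC)CC)CC[C@](C)(CC(O[Li])=CC)[C@H]1C(=C)O[Li] | intermediate
19 | (1R,4R,5R,8R)-1,8-dimethyl-4-(propan-2-yl)-4-(triethylsilyloxy)bicyclo[5.3.0]decane-6,9-dione (trans-fused; key-step product; C8 epimerisable) | CC(C)[C@]1(O[Si](CC)(CC)CC)CC[C@]2(C)CC(=O)[C@H](C)CC(=O)[C@H]21 | intermediate
20 | (1R,4R,5R,8R)-4-hydroxy-1,8-dimethyl-4-(propan-2-yl)bicyclo[5.3.0]decane-6,9-dione | CC(C)[C@]1(O)CC[C@]2(C)CC(=O)[C@H](C)CC(=O)[C@H]21 | intermediate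
21 | tetramethylammonium diacetoxy(hydrido)borate bound through the C4 oxygen of 20 (not isolated) | CC(C)[C@]1(O[BH-](OC(C)=O)OC(C)=O)CC[C@]2(C)CC(=O)[C@H](C)CC(=O)[C@H]21.C[N+](C)(C)C | intermediate
22 | (1R,4R,5S,6S,8R)-4,6-dihydroxy-1,8-dimethyl-4-(propan-2-yl)bicyclo[5.3.0]decan-9-one (4β-OH, 6α-OH) | CC(C)[C@]1(O)CC[C@]2(C)CC(=O)[C@H](C)C[C@H](O)[C@H]21 | intermediate
23 | (1R,4R,5S,6S)-1,8-dimethyl-4-(propan-2-yl)-4,6,9-tris(trimethylsilyloxy)bicyclo[5.3.0]dec-8-ene | CC(C)[C@]1(O[Si](C)(C)C)CC[C@]2(C)CC(O[Si](C)(C)C)=C(C)C[C@H](O[Si](C)(C)C)[C@H]21 | intermediate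
24 | lithium (1R,4R,5S,6S)-1,8-dimethyl-4-(propan-2-yl)-4,6-bis(trimethylsilyloxy)bicyclo[5.3.0]dec-8-en-9-olate (not isolated) | CC(C)[C@]1(O[Si](C)(C)C)CC[C@]2(C)CC(O[Li])=C(C)C[C@H](O[Si](C)(C)C)[C@H]21 | intermediate
25 | (1R,4R,5S,6S)-1,8-dimethyl-4-(propan-2-yl)-4,6-bis(trimethylsilyloxy)bicyclo[5.3.0]dec-8-en-9-yl trifluoromethanesulfonate | CC(C)[C@]1(O[Si](C)(C)C)CC[C@]2(C)CC(OS(=O)(=O)C(F)(F)F)=C(C)C[C@H](O[Si](C)(C)C)[C@H]21 | intermediate
26 | (1R,4R,5S,6S)-1,8-dimethyl-4-(propan-2-yl)-4,6-bis(trimethylsilyloxy)bicyclo[5.3.0]dec-8-ene (not isolated) | CC(C)[C@]1(O[Si](C)(C)C)CC[C@]2(C)CC=C(C)C[C@H](O[Si](C)(C)C)[C@H]21 | intermediate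
27 | (1R,4R,5S,6S)-1,8-dimethyl-4-(propan-2-yl)bicyclo[5.3.0]dec-8-ene-4,6-diol (4β-OH, 6α-OH) | CC(C)[C@]1(O)CC[C@]2(C)CC=C(C)C[C@H](O)[C@H]21 | intermediate
28 | (1R,4R,5S,6S,8R,9S)-8,9-epoxy-1,8-dimethyl-4-(propan-2-yl)bicyclo[5.3.0]decane-4,6-diol (8α,9α-epoxide) | CC(C)[C@]1(O)CC[C@]2(C)C[C@@H]3O[C@]3(C)C[C@H](O)[C@H]21 | intermediate
29 | 4-(benzyloxy)benzoyl chloride | O=C(Cl)c1ccc(OCc2ccccc2)cc1 | starting material
30 | (1R,4R,5S,6S,8R,9S)-8,9-epoxy-4-hydroxy-1,8-dimethyl-4-(propan-2-yl)bicyclo[5.3.0]decan-6-yl 4-(benzyloxy)benzoate | CC(C)[C@]1(O)CC[C@]2(C)C[C@@H]3O[C@]3(C)C[C@H](OC(=O)c4ccc(OCc5ccccc5)cc4)[C@H]21 | intermediate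
31 | (1R,4R,5S,6S,8S,9S)-4,8,9-trihydroxy-1,8-dimethyl-4-(propan-2-yl)bicyclo[5.3.0]decan-6-yl 4-(benzyloxy)benzoate | CC(C)[C@]1(O)CC[C@]2(C)C[C@H](O)[C@@](C)(O)C[C@H](OC(=O)c3ccc(OCc4ccccc4)cc3)[C@H]21 | intermediate
32 | CNP0197754.1, (1R,4R,5S,6S,8S,9S)-4,8,9-trihydroxy-1,8-dimethyl-4-(propan-2-yl)bicyclo[5.3.0]decan-6-yl 4-hydroxybenzoate | CC(C)[C@]1(O)CC[C@]2(C)C[C@H](O)[C@@](C)(O)C[C@H](OC(=O)c3ccc(O)cc3)[C@H]21 | target

**Totals and risks**
Total step count: 19. Longest linear sequence: 19 steps (1 → 32; 4, 10 and 29 are bought).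

Three steps most likely to fail:

1. Step 10 (bears the label "Proposed new method:"). What may go wrong: the mono-enolate closes onto the other carbonyl in a six-membered aldol before the second deprotonation, two molecules couple instead of one ring closing, or the ethyl ketone enolises towards C10. Fallback with known chemistry, which closes the ring by olefin metathesis at C8=C9 instead of by the C7–C8 coupling: it sets out from 4 and comes back to the route at 27. Allylmagnesium bromide followed by cold dilute acid turns 4 into 3-(prop-2-en-1-yl)cyclopent-2-en-1-one F1. The copper-catalysed Me3Al addition and TMSOTf trapping of step 4 then give the (R)-silyl enol ether F2. MeLi followed by 3-methylbut-3-enal F3 (made from commercial 3-methylbut-3-en-1-ol with Dess–Martin periodinane and used crude) gives the aldol F4. iPrMgCl/CeCl3 adds as in step 6 to give the diene diol F5. Second-generation Grubbs catalyst, RuCl2(=CHPh)(PCy3)(H2IMes), closes the trisubstituted C8=C9 alkene to the cycloheptene diol F6. Dess–Martin oxidation gives the C6 ketone F7, and the Me4NBH(OAc)3 reduction of step 12, directed by the C4 hydroxyl, sets 6α-OH and gives 27.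

2. Step 6. What may go wrong: enolisation or retro-aldol cleavage of the β-oxido ketone, or β-hydride reduction by the secondary alkyl reagent, outruns addition to the hindered carbonyl. Fallback: a samarium Barbier coupling, which is a single-electron reductive addition in place of a polar organometallic addition. It sets out from 12, which is treated with 2-iodopropane and SmI2 (divalent samarium) in THF/HMPA, and comes back at 13; no new compound is made.

3. Step 8. What may go wrong: the hindered tertiary hydroxyl silylates slowly, so that enol silylation of the methyl ketone or acid-promoted loss of water from the β-hydroxy ketone intervenes. Fallback: the silyl group is put on before the ketone exists; it sets out from 13 and comes back at 15, replacing steps 7 and 8. Ac2O, pyridine and DMAP acetylate only the secondary hydroxyl to give the C6 acetate F8. TESOTf and 2,6-lutidine then give the C4 silyl ether acetate F9, K2CO3 in MeOH removes the acetate to give the C6 alcohol F10, and Dess–Martin oxidation gives 15.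

**Further compounds**
F1 | step 10 | 3-(prop-2-en-1-yl)cyclopent-2-en-1-one | O=C1C=C(CC=C)CC1
F2 | step 10 | trimethyl{[(5R)-5-methyl-5-(prop-2-en-1-yl)cyclopent-1-en-1-yl]oxy}silane | C[Si](C)(C)OC1=C[C@@](C)(CC=C)CC1
F3 | step 10 | 3-methylbut-3-enal | C=C(C)CC=O
F4 | step 10 | (2S,3R)-2-(1-hydroxy-3-methylbut-3-en-1-yl)-3-methyl-3-(prop-2-en-1-yl)cyclopentan-1-one (carbinol epimers) | C=C(C)CC(O)[C@H]1C(=O)CC[C@]1(C)CC=C
F5 | step 10 | (1R,2S,3R)-2-(1-hydroxy-3-methylbut-3-en-1-yl)-3-methyl-3-(prop-2-en-1-yl)-1-(propan-2-yl)cyclopentan-1-ol (carbinol epimers) | C=C(C)CC(O)[C@H]1[C@](O)(C(C)C)CC[C@]1(C)CC=C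
F6 | step 10 | (1R,4R,5S)-1,8-dimethyl-4-(propan-2-yl)bicyclo[5.3.0]dec-8-ene-4,6-diol (C6 epimers) | CC(C)[C@]1(O)CC[C@]2(C)CC=C(C)CC(O)[C@H]21
F7 | step 10 | (1R,4R,5R)-4-hydroxy-1,8-dimethyl-4-(propan-2-yl)bicyclo[5.3.0]dec-8-en-6-one | CC(C)[C@]1(O)CC[C@]2(C)CC=C(C)CC(=O)[C@H]21
F0 | step 6 | none | none
F8 | step 8 | 1-[(1S,2R,5R)-2-hydroxy-5-methyl-5-(2-methylidenebutyl)-2-(propan-2-yl)cyclopentyl]ethyl acetate (carbinol epimers) | CC(OC(C)=O)[C@H]1[C@](O)(C(C)C)CC[C@]1(C)CC(=C)CC
F9 | step 8 | 1-[(1S,2R,5R)-2-methyl-2-(2-methylidenebutyl)-5-(propan-2-yl)-5-(triethylsilyloxy)cyclopentyl]ethyl acetate (carbinol epimers) | CC(OC(C)=O)[C@H]1[C@](O[Si](CC)(CC)CC)(C(C)C)CC[C@]1(C)CC(=C)CC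
F10 | step 8 | 1-[(1S,2R,5R)-2-methyl-2-(2-methylidenebutyl)-5-(propan-2-yl)-5-(triethylsilyloxy)cyclopentyl]ethan-1-ol (carbinol epimers) | CC(O)[C@H]1[C@](O[Si](CC)(CC)CC)(C(C)C)CC[C@]1(C)CC(=C)CC
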